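**Strategy.** Everything rests on making the epoxide-bearing six-membered ring (C1–C6, carotenoid numbering) by inserting its unfunctionalised C3–C4 ethano unit between C2 and C5 of an acyclic keto aldehyde, 2,2-dimethyl-3-oxopentanal. Because C1 is quaternary, C5 is the only enolisable carbon and C2 a non-enolisable aldehyde. A vinylphosphonium salt therefore acts as a traceless two-carbon linchpin: the C5 enolate adds to it and the resulting ylide olefinates C2, so the C4–C5 and C2–C3 bonds form in one operation. The C6 ketone left in the ring then fixes the C5=C6 alkene, which is epoxidised enantioselectively, and the polyene is assembled by C15 + C10 + C15 Wittig couplings.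

Key step: step 2

Remark on the chemistry: (R)-α-ionone 19 is assumed to be bought enantiomerically pure; its stereocentre becomes C6' and is carried through unchanged. The Sharpless face assignment in step 7 was derived from the known L-(+)-tartrate outcome for simple allylic alcohols.

**Step 1**
Reactants: 1 4-(2-methylprop-1-en-1-yl)morpholine; 2 propanoyl chloride
Product: 4 2,2-dimethyl-3-oxopentanal, via iminium chloride 3 (not isolated)
Conditions: 2 (1.0 equiv), Et2O, 0 °C to reflux; then H2O, rt
Reagents that add atoms: water, O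
Why: C-acylation of an aldehyde enamine (Stork enamine acylation): the nucleophilic β-carbon of 1 attacks the acid chloride, the iminium salt 3 cannot lose a proton because the new centre is quaternary, and water hydrolyses it to the β-keto aldehyde.

**Step 2**
Reactants: 4 2,2-dimethyl-3-oxopentanal; 5 vinyltriphenylphosphonium bromide
Product: 7 2,2,6-trimethylcyclohex-3-en-1-one (racemic), via phosphorus ylide 6 (not isolated)
Conditions: NaH (1.05 equiv), 5 (1.2 equiv), THF, 0 °C (slow addition of 4), then reflux
Reagents that add atoms: none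
Why: NaH removes a proton from the only enolisable carbon of 4 (the ketone CH2, future C5), the enolate adds through carbon to the vinylphosphonium salt to make the C4–C5 bond and ylide 6, and 6 closes onto the neopentyl aldehyde (future C2) by intramolecular Wittig olefination, making the C2–C3 bond as a ring alkene. The closest known reaction type is the Schweizer annulation, the conjugate addition of a keto enolate to vinyltriphenylphosphonium bromide followed by intramolecular Wittig reaction. The one ring formed (the future C1–C6 carbocycle) closes by 6-exo-trig attack of the ylide carbon on the aldehyde, and a six-membered ring can hold only the Z alkene. The only new stereocentre, C5, forms as a racemate next to the ketone and needs no control because step 4 erases it. The step needs C- over O-attack of the enolate and conjugate addition faster than aldol self-condensation or deformylation; the soft cationic acceptor in excess, slow addition of 4 and shielding of the aldehyde by quaternary C1 should secure this, and the absence of any other acidic C–H fixes the regiochemistry.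

**Step 3**
Reactants: 7 2,2,6-trimethylcyclohex-3-en-1-one
Product: 8 2,2,6-trimethylcyclohexan-1-one (racemic)
Conditions: H2 (1 atm), 10% Pd on carbon, EtOAc, rt
Reagents that add atoms: none
Why: Catalytic hydrogenation saturates the disubstituted C2=C3 alkene left by the Wittig closure and should leave the hindered ketone untouched; the C5 centre stays racemic, which is irrelevant.

**Step 4**
Reactants: 8 2,2,6-trimethylcyclohexan-1-one
Product: 9 2,6,6-trimethylcyclohex-1-en-1-yl trifluoromethanesulfonate
Conditions: LiN(i-Pr)2, THF, −78 °C; then PhNTf2, −78 °C to rt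
Reagents that add atoms: N-phenylbis(trifluoromethanesulfonimide), O=S(=O)(N(c1ccccc1)S(=O)(=O)C(F)(F)F)C(F)(F)F
Why: C1 is quaternary, so the base can only remove the C5 hydrogen and the tetrasubstituted enolate is trapped on oxygen (enol triflate formation), which erases the racemic C5 centre and places the alkene exactly at C5=C6.

**Step 5**
Reactants: 9 2,6,6-trimethylcyclohex-1-en-1-yl trifluoromethanesulfonate
Product: 10 methyl 2,6,6-trimethylcyclohex-1-ene-1-carboxylate
Conditions: Pd(OAc)2 (5 mol %), 1,3-bis(diphenylphosphino)propane, CO (1 atm), MeOH, Et3N, DMF, 70 °C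
Reagents that add atoms: carbon monoxide, [C-]#[O+]; methanol, CO
Why: Palladium-catalysed methoxycarbonylation of an enol triflate (oxidative addition to zerovalent palladium, CO insertion, methanolysis of the acyl palladium complex) attaches C7 to C6, the ring fixing the alkene geometry.

**Step 6**
Reactants: 10 methyl 2,6,6-trimethylcyclohex-1-ene-1-carboxylate
Product: 11 (2,6,6-trimethylcyclohex-1-en-1-yl)methanol
Conditions: i-Bu2AlH (2.5 equiv), CH2Cl2, −78 to 0 °C; Rochelle salt work-up
Reagents that add atoms: none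
Why: 1,2-Reduction of the conjugated ester by the aluminium hydride gives the allylic alcohol needed to direct the epoxidation.

**Step 7**
Reactants: 11 (2,6,6-trimethylcyclohex-1-en-1-yl)methanol
Product: 12 [(1R,6R)-2,2,6-trimethyl-7-oxabicyclo[4.1.0]heptan-1-yl]methanol
Conditions: Ti(OiPr)4 (0.2 equiv), D-(−)-diisopropyl tartrate (0.25 equiv), t-BuOOH, 4 Å molecular sieves, CH2Cl2, −20 °C
Reagents that add atoms: tert-butyl hydroperoxide, CC(C)(C)OO
Why: Katsuki–Sharpless asymmetric epoxidation: the allylic alkoxide binds the titanium tartrate catalyst and the D-(−)-tartrate delivers the peroxide oxygen to the alkene face opposite to the one used by L-(+)-tartrate (which gives 2S-epoxy alcohols from simple allylic alcohols), setting C5 and C6 together, necessarily cis, as (5R,6R) in target numbering.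

**Step 8**
Reactants: 12 [(1R,6R)-2,2,6-trimethyl-7-oxabicyclo[4.1.0]heptan-1-yl]methanol
Product: 13 (1S,6R)-2,2,6-trimethyl-7-oxabicyclo[4.1.0]heptane-1-carbaldehyde
Conditions: (n-Pr)4N[RuO4] (5 mol %), N-methylmorpholine N-oxide, 4 Å molecular sieves, CH2Cl2, rt
Reagents that add atoms: none
Why: Ley–Griffith oxidation under neutral conditions takes the primary alcohol to the aldehyde; the carbon next to the carbonyl is quaternary, so no epimerisation or elimination can occur and the epoxide should stay intact (the descriptor at C1 changes only because the priorities change).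

**Step 9**
Reactants: 13 (1S,6R)-2,2,6-trimethyl-7-oxabicyclo[4.1.0]heptane-1-carbaldehyde; 14 ethyl (2E)-4-(diethoxyphosphoryl)-3-methylbut-2-enoate
Product: 15 ethyl (2E,4E)-3-methyl-5-[(1S,6R)-2,2,6-trimethyl-7-oxabicyclo[4.1.0]heptan-1-yl]penta-2,4-dienoate
Conditions: 14, NaH, THF, 0 °C; then 13, 0 °C to rt
Reagents that add atoms: none
Why: Vinylogous Horner–Wadsworth–Emmons olefination: the phosphonate-stabilised anion attacks the hindered but non-enolisable aldehyde and loss of phosphate should give the new C7=C8 bond as the E isomer, any 9Z isomer being removed by chromatography; the epoxide stereocentres are not involved.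

**Step 10**
Reactants: 15 ethyl (2E,4E)-3-methyl-5-[(1S,6R)-2,2,6-trimethyl-7-oxabicyclo[4.1.0]heptan-1-yl]penta-2,4-dienoate
Product: 16 (2E,4E)-3-methyl-5-[(1S,6R)-2,2,6-trimethyl-7-oxabicyclo[4.1.0]heptan-1-yl]penta-2,4-dien-1-ol
Conditions: i-Bu2AlH, CH2Cl2, −78 °C
Reagents that add atoms: none
Why: 1,2-Reduction of the dienoate at low temperature gives the allylic alcohol while the fully substituted, hindered epoxide should be inert to the hydride.

**Step 11**
Reactants: 16 (2E,4E)-3-methyl-5-[(1S,6R)-2,2,6-trimethyl-7-oxabicyclo[4.1.0]heptan-1-yl]penta-2,4-dien-1-ol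
Product: 18 [(2E,4E)-3-methyl-5-[(1S,6R)-2,2,6-trimethyl-7-oxabicyclo[4.1.0]heptan-1-yl]penta-2,4-dien-1-yl]triphenylphosphonium bromide, via allylic bromide 17 (not isolated)
Conditions: CBr4, PPh3, CH2Cl2, −20 °C; then PPh3, rt
Reagents that add atoms: tetrabromomethane, BrC(Br)(Br)Br; triphenylphosphine, c1ccc(cc1)P(c1ccccc1)c1ccccc1
Why: Appel bromination under neutral conditions gives the primary allylic bromide 17, which is quaternised in the same flask by SN2 attack of triphenylphosphine, avoiding the acid that would rearrange the epoxide to a furanoid oxide.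

**Step 12**
Reactants: 19 (R)-α-ionone, (3E)-4-[(1R)-2,6,6-trimethylcyclohex-2-en-1-yl]but-3-en-2-one; 20 vinylmagnesium bromide
Product: 21 (1E)-3-methyl-1-[(1R)-2,6,6-trimethylcyclohex-2-en-1-yl]penta-1,4-dien-3-ol (both C3 epimers)
Conditions: 20, THF, 0 °C
Reagents that add atoms: none
Why: Grignard 1,2-addition to the enone carbonyl; the new carbinol centre forms unselectively but becomes sp2 in the next step, and the C6' centre is untouched.

**Step 13**
Reactants: 21 (1E)-3-methyl-1-[(1R)-2,6,6-trimethylcyclohex-2-en-1-yl]penta-1,4-dien-3-ol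
Product: 22 [(2E,4E)-3-methyl-5-[(1R)-2,6,6-trimethylcyclohex-2-en-1-yl]penta-2,4-dien-1-yl]triphenylphosphonium bromide
Conditions: PPh3·HBr, MeOH, rt
Reagents that add atoms: triphenylphosphine hydrobromide, [Br-].c1ccc(cc1)[PH+](c1ccccc1)c1ccccc1
Why: Acid-promoted ionisation of the tertiary bis-allylic alcohol gives a pentadienyl cation that triphenylphosphine captures at the primary terminus (allylic transposition, SN1' type), which should give the conjugated E,E-dienyl phosphonium salt with C6' unchanged.

**Step 14**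
Reactants: 22 [(2E,4E)-3-methyl-5-[(1R)-2,6,6-trimethylcyclohex-2-en-1-yl]penta-2,4-dien-1-yl]triphenylphosphonium bromide; 23 (2E,4E,6E)-2,7-dimethylocta-2,4,6-trienedial
Product: 24 (2E,4E,6E,8E,10E,12E)-2,7,11-trimethyl-13-[(1R)-2,6,6-trimethylcyclohex-2-en-1-yl]trideca-2,4,6,8,10,12-hexaenal
Conditions: 23 (3 equiv), NaOMe, MeOH/CH2Cl2, 0 °C to rt; then I2 (cat.), hexane, rt
Reagents that add atoms: none
Why: Wittig reaction of the semi-stabilised ylide from 22 with one aldehyde group of the symmetrical dialdehyde, used in excess to suppress double condensation, forms C11'=C12', and iodine-catalysed equilibration should convert the Z isomer at the new bond into the E isomer.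

**Step 15**
Reactants: 18 [(2E,4E)-3-methyl-5-[(1S,6R)-2,2,6-trimethyl-7-oxabicyclo[4.1.0]heptan-1-yl]penta-2,4-dien-1-yl]triphenylphosphonium bromide; 24 (2E,4E,6E,8E,10E,12E)-2,7,11-trimethyl-13-[(1R)-2,6,6-trimethylcyclohex-2-en-1-yl]trideca-2,4,6,8,10,12-hexaenal
Product: 25 (5R,6S,6'R)-5,6-epoxy-5,6-dihydro-β,ε-carotene (all-E)
Conditions: NaOMe, MeOH/CH2Cl2, 0 °C to rt; then n-heptane, reflux, dark (Z to E)
Reagents that add atoms: none
Why: Wittig reaction of the ylide from 18 with the C25 aldehyde forms the C11=C12 bond and completes the C40 skeleton; the 11Z isomer formed alongside should equilibrate thermally to the all-E polyene, and the three stereocentres (C5, C6, C6') are not touched.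

**Compound list**
1 | 4-(2-methylprop-1-en-1-yl)morpholine | CC(C)=CN1CCOCC1 | starting material
2 | propanoyl chloride | CCC(Cl)=O | starting material
3 | 4-(2,2-dimethyl-3-oxopentylidene)morpholin-4-ium chloride (not isolated) | CCC(=O)C(C)(C)C=[N+]1CCOCC1.[Cl-] | intermediate
4 | 2,2-dimethyl-3-oxopentanal | CCC(=O)C(C)(C)C=O | intermediate
5 | vinyltriphenylphosphonium bromide | C=C[P+](c1ccccc1)(c1ccccc1)c1ccccc1.[Br-] | starting material
6 | 2,2,4-trimethyl-3-oxo-6-(triphenyl-λ5-phosphanylidene)hexanal, phosphorus ylide (not isolated, racemic) | CC(CC=P(c1ccccc1)(c1ccccc1)c1ccccc1)C(=O)C(C)(C)C=O | intermediate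
7 | 2,2,6-trimethylcyclohex-3-en-1-one (racemic) | CC1CC=CC(C)(C)C1=O | intermediate
8 | 2,2,6-trimethylcyclohexan-1-one (racemic) | CC1CCCC(C)(C)C1=O | intermediate
9 | 2,6,6-trimethylcyclohex-1-en-1-yl trifluoromethanesulfonate | CC1=C(OS(=O)(=O)C(F)(F)F)C(C)(C)CCC1 | intermediate
10 | methyl 2,6,6-trimethylcyclohex-1-ene-1-carboxylate | COC(=O)C1=C(C)CCCC1(C)C | intermediate
11 | (2,6,6-trimethylcyclohex-1-en-1-yl)methanol | OCC1=C(C)CCCC1(C)C | intermediate
12 | [(1R,6R)-2,2,6-trimethyl-7-oxabicyclo[4.1.0]heptan-1-yl]methanol | OC[C@@]12O[C@]1(C)CCCC2(C)C | intermediate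
13 | (1S,6R)-2,2,6-trimethyl-7-oxabicyclo[4.1.0]heptane-1-carbaldehyde | O=C[C@@]12O[C@]1(C)CCCC2(C)C | intermediate
14 | ethyl (2E)-4-(diethoxyphosphoryl)-3-methylbut-2-enoate | CCOC(=O)/C=C(\C)CP(=O)(OCC)OCC | starting material
15 | ethyl (2E,4E)-3-methyl-5-[(1S,6R)-2,2,6-trimethyl-7-oxabicyclo[4.1.0]heptan-1-yl]penta-2,4-dienoate | CCOC(=O)/C=C(C)/C=C/[C@@]12O[C@]1(C)CCCC2(C)C | intermediate
16 | (2E,4E)-3-methyl-5-[(1S,6R)-2,2,6-trimethyl-7-oxabicyclo[4.1.0]heptan-1-yl]penta-2,4-dien-1-ol | OC/C=C(C)/C=C/[C@@]12O[C@]1(C)CCCC2(C)C | intermediate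
17 | (1S,6R)-1-[(1E,3E)-5-bromo-3-methylpenta-1,3-dien-1-yl]-2,2,6-trimethyl-7-oxabicyclo[4.1.0]heptane (not isolated) | BrC/C=C(C)/C=C/[C@@]12O[C@]1(C)CCCC2(C)C | intermediate
18 | [(2E,4E)-3-methyl-5-[(1S,6R)-2,2,6-trimethyl-7-oxabicyclo[4.1.0]heptan-1-yl]penta-2,4-dien-1-yl]triphenylphosphonium bromide | [Br-].C(/C=C(C)/C=C/[C@@]12O[C@]1(C)CCCC2(C)C)[P+](c1ccccc1)(c1ccccc1)c1ccccc1 | intermediate
19 | (R)-α-ionone, (3E)-4-[(1R)-2,6,6-trimethylcyclohex-2-en-1-yl]but-3-en-2-one | CC1=CCCC(C)(C)[C@H]1/C=C/C(C)=O | starting material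
20 | vinylmagnesium bromide | C=C[Mg]Br | starting material
21 | (1E)-3-methyl-1-[(1R)-2,6,6-trimethylcyclohex-2-en-1-yl]penta-1,4-dien-3-ol (both C3 epimers) | CC1=CCCC(C)(C)[C@H]1/C=C/C(C)(O)C=C | intermediate
22 | [(2E,4E)-3-methyl-5-[(1R)-2,6,6-trimethylcyclohex-2-en-1-yl]penta-2,4-dien-1-yl]triphenylphosphonium bromide | CC1=CCCC(C)(C)[C@H]1/C=C/C(C)=C/C[P+](c1ccccc1)(c1ccccc1)c1ccccc1.[Br-] | intermediate
23 | (2E,4E,6E)-2,7-dimethylocta-2,4,6-trienedial | O=C/C(C)=C/C=C/C=C(C)/C=O | starting material
24 | (2E,4E,6E,8E,10E,12E)-2,7,11-trimethyl-13-[(1R)-2,6,6-trimethylcyclohex-2-en-1-yl]trideca-2,4,6,8,10,12-hexaenal | CC1=CCCC(C)(C)[C@H]1/C=C/C(C)=C/C=C/C(C)=C/C=C/C=C(C)/C=O | intermediate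
25 | (5R,6S,6'R)-5,6-epoxy-5,6-dihydro-β,ε-carotene | CC1=CCCC(C)(C)[C@H]1/C=C/C(C)=C/C=C/C(C)=C/C=C/C=C(C)/C=C/C=C(C)/C=C/[C@@]12O[C@]1(C)CCCC2(C)C | target

**Step count.** Total: 15 steps. Longest linear sequence: 12 steps (steps 1–11, then 15).

**Steps most likely to fail**

Step 2. The unstabilised enolate of 4 may undergo aldol self-condensation or base-induced deformylation faster than conjugate addition, or attack 5 through oxygen. The fallback runs the same ring closure with a doubly stabilised carbon nucleophile that needs only a weak base. It sets out from 1, which is acylated with methyl 3-chloro-2-methyl-3-oxopropanoate in place of 2 and hydrolysed to methyl 2,4,4-trimethyl-3,5-dioxopentanoate F1. K2CO3 and 5 in MeCN at reflux then take the β-keto ester enolate through the same conjugate addition and intramolecular Wittig closure to methyl 1,3,3-trimethyl-2-oxocyclohex-4-ene-1-carboxylate F2. Krapcho dealkoxycarbonylation (LiCl, wet DMSO, 150 °C) comes back to the route at 7.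

Step 11. Ionisation of the dienylic bromide or traces of acid may open the epoxide (furanoid rearrangement), and the extended ylide of step 15 may open it as well. The fallback reverses the polarity of the last coupling and sets out from 16 and 24. Alcohol 16 is oxidised with MnO2 to (2E,4E)-3-methyl-5-[(1S,6R)-2,2,6-trimethyl-7-oxabicyclo[4.1.0]heptan-1-yl]penta-2,4-dienal F5. Aldehyde 24 is reduced with NaBH4 to (2E,4E,6E,8E,10E,12E)-2,7,11-trimethyl-13-[(1R)-2,6,6-trimethylcyclohex-2-en-1-yl]trideca-2,4,6,8,10,12-hexaen-1-ol F6, which triphenylphosphine hydrobromide converts into the corresponding C25 triphenylphosphonium bromide F7, no epoxide being present. Wittig reaction of F7 with F5 (NaOMe, then thermal equilibration) comes back to the route at 25.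

Step 7. Facial selectivity may be poor and turnover slow at the hindered tetrasubstituted alkene, and the titanium Lewis acid may open the product. The fallback is racemic directed epoxidation followed by classical resolution and sets out from 11. VO(acac)2 and t-BuOOH give racemic (2,2,6-trimethyl-7-oxabicyclo[4.1.0]heptan-1-yl)methanol F3. Esterification with (S)-O-acetylmandelic acid (dicyclohexylcarbodiimide, 4-dimethylaminopyridine) gives two diastereomeric esters, separated by chromatography or crystallisation to [(1R,6R)-2,2,6-trimethyl-7-oxabicyclo[4.1.0]heptan-1-yl]methyl (2S)-2-acetoxy-2-phenylacetate F4. K2CO3 in MeOH comes back to the route at 12.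

**Further compounds**
F1 | step 2 | methyl 2,4,4-trimethyl-3,5-dioxopentanoate | COC(=O)C(C)C(=O)C(C)(C)C=O
F2 | step 2 | methyl 1,3,3-trimethyl-2-oxocyclohex-4-ene-1-carboxylate (racemic) | COC(=O)C1(C)CC=CC(C)(C)C1=O
F3 | step 7 | (2,2,6-trimethyl-7-oxabicyclo[4.1.0]heptan-1-yl)methanol (racemic, cis-fused) | OCC12OC1(C)CCCC2(C)C
F4 | step 7 | [(1R,6R)-2,2,6-trimethyl-7-oxabicyclo[4.1.0]heptan-1-yl]methyl (2S)-2-acetoxy-2-phenylacetate | CC(=O)O[C@@H](c1ccccc1)C(=O)OC[C@@]12O[C@]1(C)CCCC2(C)C
F5 | step 11 | (2E,4E)-3-methyl-5-[(1S,6R)-2,2,6-trimethyl-7-oxabicyclo[4.1.0]heptan-1-yl]penta-2,4-dienal | O=C/C=C(C)/C=C/[C@@]12O[C@]1(C)CCCC2(C)C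
F6 | step 11 | (2E,4E,6E,8E,10E,12E)-2,7,11-trimethyl-13-[(1R)-2,6,6-trimethylcyclohex-2-en-1-yl]trideca-2,4,6,8,10,12-hexaen-1-ol | CC1=CCCC(C)(C)[C@H]1/C=C/C(C)=C/C=C/C(C)=C/C=C/C=C(C)/CO
F7 | step 11 | [(2E,4E,6E,8E,10E,12E)-2,7,11-trimethyl-13-[(1R)-2,6,6-trimethylcyclohex-2-en-1-yl]trideca-2,4,6,8,10,12-hexaen-1-yl]triphenylphosphonium bromide | CC1=CCCC(C)(C)[C@H]1/C=C/C(C)=C/C=C/C(C)=C/C=C/C=C(C)/C[P+](c1ccccc1)(c1ccccc1)c1ccccc1.[Br-]
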